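- In a one-step world L would pass straight to Z on a single clock. These flasks put X between them, so the fraction of the charge standing as Z grows, per minute, by a first-order rate constant times the fraction standing as X.
- This is asked of four recipes, read from four earlier runs:

| flask | L | Q | temperature | remark | time |
|---|---|---|---|---|---|
| violet | 0.30 M | 1 equiv | 30 °C | run made earlier |  |
| red | 0.20 M | 1 equiv | 41 °C | run made earlier |  |
| teal | 0.45 M | 1 equiv | 30 °C | run made earlier |  |
| amber | 0.30 M | 0.50 equiv | 41 °C | run made earlier |  |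
| Sunday's | 0.30 M | 1.00 equiv | 35 °C | everything together at the start | 3.0 min |
| Tuesday's | 0.30 M (fed, over 2.0 min) | 1.00 equiv |  | the addition at 15 °C, then warmed to 35 °C; the feed brings no volume worth counting | 3.0 min |
| Friday's | 0.30 M | 1.00 equiv (fed, over 2.0 min) | 35 °C | all else is in the flask from the start; the feed brings no volume worth counting | 3.0 min |
| Monday's | 0.30 M (fed, over 2.0 min) | 1.00 equiv | 35 °C | all else is in the flask from the start; the feed brings no volume worth counting | 3.0 min |

violet run (percent of the L charged)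

| time / min | Z / % | X / % |
|---|---|---|
| 0.250 | 0.4 | 7.6 |
| 0.333 | 2.0 | 9.4 |
| 0.500 | 2.6 | 10.7 |
| 0.833 | 4.3 | 15.8 |
| 1.33 | 9.8 | 14.9 |
| 2.00 | 15.9 | 13.2 |
| 3.00 | 23.1 | 9.0 |

red run (percent of the L charged)

| time / s | Z / % | X / % |
|---|---|---|
| 15.0 | 1.6 | 7.9 |
| 30.0 | 9.1 | 9.3 |
| 50.0 | 17.0 | 8.3 |
| 60.0 | 20.6 | 9.0 |
| 80.0 | 27.9 | 5.0 |
| 90.0 | 27.1 | 4.6 |
| 120 | 32.7 | 4.0 |

teal run (percent of the L charged)

| time / s | Z / % | X / % |
|---|---|---|
| 10.0 | 0.2 | 8.8 |
| 12.0 | 0.5 | 9.3 |
| 20.0 | 0 | 14.0 |
| 30.0 | 2.6 | 13.0 |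
| 50.0 | 6.6 | 16.7 |
| 80.0 | 11.0 | 13.7 |
| 120 | 20.2 | 12.5 |

amber run (percent of the L charged)

| time / s | Z / % | X / % |
|---|---|---|
| 10.0 | 1.5 | 6.1 |
| 15.0 | 1.7 | 7.4 |
| 30.0 | 8.0 | 6.8 |
| 60.0 | 15.1 | 4.5 |
| 120 | 24.1 | 3.3 |

(each reading ± 1 percentage point)

- steps that have been proposed: L + Q -> X; Q + X -> E; Q + E -> J; X -> Z

* the flask that comes out highest in amount of Z, in percent of the L charged; "all alike" if 1.5 percentage points covers them all (Sunday's / Tuesday's / Friday's / Monday's / all alike)
* amount of Z at the end, in percent of the L charged, Sunday's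
* amount of Z at the end, in percent of the L charged, Tuesday's
* amount of Z at the end, in percent of the L charged, Friday's
* amount of Z at the end, in percent of the L charged, Monday's

- Which numbers must be known well? Q + E → J lies beyond X and reaches Z through Q. The constants of L + Q → X and Q + X → E reach Z through the level of X, which the runs show directly: violet's highest X reading is 15.8 %.
- The X → Z constant at 15 °C can be poor. Reading it from the runs gives 0.649 min⁻¹ at 30 °C from violet's last two readings, and 2.35 min⁻¹ at 41 °C from red's last six, both carrying the scatter. A straight line in ln k gives 0.112 min⁻¹ at 15 °C. With X taken at 7.90 %, Tuesday's cold feed makes 1.8 percentage points of Z, so an error of that size stays inside the forecast's 4 points margin.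
- The same line gives the fraction of X turned into Z per minute at 35 °C, 1.16 min⁻¹; the forecast has 1.24 /min. This constant must be good, since a minute at 35 °C makes ten times the Z of a cold minute from the same X.
- The crossing comes at Tuesday's warming: the time of the X → Z step taken by itself is longer than the feed, 8.93 min against 2.0 min, then shorter than the warm stretch, 0.862 min against 1.00 min. Q + X → E takes X as well, so these two times belong to the X → Z step and are not lifetimes of X.
- The forecast gives 29 %, 15 %, 27 % and 24 %, with Sunday's highest: “Tuesday's makes little Z during the cold feed and has only one warm minute”.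

    L + Q → X (k = 0.0320 M⁻¹ s⁻¹, Ea = 48.0 kJ mol⁻¹)
    Q + X → E (k = 0.0730 M⁻¹ s⁻¹, Ea = 51.0 kJ mol⁻¹)
    Q + E → J (k = 0.0170 M⁻¹ s⁻¹, Ea = 69.0 kJ mol⁻¹)
    X → Z (k = 0.0210 s⁻¹, Ea = 94.0 kJ mol⁻¹)
    (constants at 35 °C)

- The flasks give 33.7 %, 16.1 %, 27.5 % and 24.4 %, with Sunday's highest. Tuesday's holds Z at 0.750 % when its cold feed ends. In Sunday's, X falls from 10.0 % to 5.02 % over the second stretch, and the carried constant times the mean X and the 1.50 min gives 13 points, while Z climbs from 20.1 % to 33.7 %. A neighbour of Tuesday's charged with 0.075 M of L ends with X at 6.41 %; that level held over the warm stretch gives 7.5 points, and its Z ends at 7.15 %.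

The numbers in the tables stem from a simulated flask with constants of no real substance.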